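## Retrosynthetic overview

1. Target ⇒ its deacetyl hydroquinone; the last step is a site-selective O-acetylation of the less hindered phenol.
2. Hydroquinone angelate ⇒ (E)-alkenyl-1,4-benzoquinone + angelic acid. The key disconnection is the C3–O bond: an enantioselective 1,6-oxa-addition in which the quinone ends as the hydroquinone and the side-chain methyl becomes the exocyclic methylene.
3. Alkenylquinone ⇒ ortho-alkenylphenol (para-oxidation) ⇒ 6-bromo-2-methoxy-3-methylphenol + (E)-alkenylzinc reagent (hydrozirconation of 6-methylhept-5-en-2-yne, Negishi coupling).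
4. Bromophenol ⇒ 2-methoxy-3-methylphenol; enyne ⇒ prenyl bromide + propynylmagnesium bromide.
5. No ring is formed: the benzene ring is bought and carried through as phenol, para-quinone and hydroquinone.

Assumption: 2-methoxy-3-methylphenol and angelic acid are bought; the sense of induction in step 5 cannot be predicted, so the catalyst enantiomer that leads to the 3S ester is found by a test reaction.

## Route

Step 1
Reactants: 1 2-methoxy-3-methylphenol
Product: 2 6-bromo-2-methoxy-3-methylphenol
Conditions: t-BuNH2 (2 equiv), Br2 (1 equiv), toluene, −78 °C to rt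
Reagents that add atoms: bromine, BrBr
Why: Amine-mediated ortho-selective electrophilic bromination, in which the N-bromoamine is delivered through hydrogen bonding to the phenol and attacks the only free ortho position (C6) rather than the para position.

Step 2
Reactants: 3 1-bromo-3-methylbut-2-ene (prenyl bromide); 4 prop-1-yn-1-ylmagnesium bromide
Product: 5 6-methylhept-5-en-2-yne
Conditions: CuBr·SMe2 (5 mol %), THF, 0 °C to rt
Reagents that add atoms: none
Why: Monovalent-copper-catalysed SN2 coupling of an alkynyl Grignard reagent with a primary allylic bromide, with attack at the unhindered CH2 end of the prenyl unit giving the skipped enyne.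

Step 3
Reactants: 5 6-methylhept-5-en-2-yne; 2 6-bromo-2-methoxy-3-methylphenol
Product: 8 2-methoxy-3-methyl-6-[(2E)-6-methylhepta-2,5-dien-2-yl]phenol, via alkenylzirconocene chloride 6 (not isolated), via alkenylzinc chloride 7 (not isolated)
Conditions: Cp2Zr(H)Cl (1.15 equiv), THF, 25 to 40 °C; ZnCl2 (1.2 equiv), 0 °C; then 2, Pd(OAc)2 (2 mol %), 2-dicyclohexylphosphino-2′,6′-dimethoxybiphenyl (4 mol %), 25 °C, slow addition of 7
Reagents that add atoms: none
Why: Syn-hydrozirconation places zirconium on the methyl-bearing alkyne carbon after equilibration (expected about 9:1, minor isomer removed by chromatography), and transmetalation to zinc followed by Negishi coupling at zerovalent palladium proceeds with retention to give the E-trisubstituted alkene, the alkenylzinc halide coupling faster than it is protonated by the free phenol.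

Step 4
Reactants: 8 2-methoxy-3-methyl-6-[(2E)-6-methylhepta-2,5-dien-2-yl]phenol
Product: 9 3-methoxy-2-methyl-5-[(2E)-6-methylhepta-2,5-dien-2-yl]cyclohexa-2,5-diene-1,4-dione
Conditions: K2[ON(SO3)2] (2.2 equiv), KH2PO4 buffer, acetone/H2O, 0 °C
Reagents that add atoms: potassium nitrosodisulfonate, [K+].[K+].[O-]S(=O)(=O)N([O])S(=O)(=O)[O-]
Why: Teuber oxidation, in which two equivalents of the nitroxyl radical convert a phenol with a free para position into the para-quinone without touching the alkenes.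

Step 5
Reactants: 9 3-methoxy-2-methyl-5-[(2E)-6-methylhepta-2,5-dien-2-yl]cyclohexa-2,5-diene-1,4-dione; 10 angelic acid [(2Z)-2-methylbut-2-enoic acid]
Product: 12 (3S)-2-(2,5-dihydroxy-3-methoxy-4-methylphenyl)-6-methylhepta-1,5-dien-3-yl (2Z)-2-methylbut-2-enoate, via ortho-quinone methide 11 (not isolated)
Conditions: 10 (1.5 equiv), 3,3′-bis(2,4,6-triisopropylphenyl)-1,1′-binaphthyl-2,2′-diyl hydrogen phosphate (10 mol %, antipode giving the 3S ester), toluene, 0 °C, argon, dark
Reagents that add atoms: none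
Why: Proposed new method: a chiral-phosphoric-acid-catalysed enantioselective 1,6-oxa-conjugate addition of a carboxylic acid to a 2-alkenyl-1,4-benzoquinone with aromatising tautomerisation, in which the catalyst hydrogen-bonds the more basic vinylogous-ester carbonyl (the one in linear conjugation with the side-chain alkene) while its phosphoryl oxygen holds angelic acid as a heterodimer that delivers carboxylate oxygen to one face of the δ-carbon (this forms the C3–O bond and sets the S centre), after which the phosphate moves a methyl proton of ortho-quinone methide 11 to oxygen to give the hydroquinone with the exocyclic methylene; the closest known reaction types are phosphoric-acid-catalysed 1,6-additions to para-quinone methides, phosphoric acid/carboxylic acid heterodimer catalysis in the enantioselective carboxylysis of epoxides and aziridines, and the Thiele–Winter acetoxylation of quinones.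

Step 6
Reactants: 12 (3S)-2-(2,5-dihydroxy-3-methoxy-4-methylphenyl)-6-methylhepta-1,5-dien-3-yl (2Z)-2-methylbut-2-enoate
Product: 13 (3S)-2-[5-(acetyloxy)-2-hydroxy-3-methoxy-4-methylphenyl]-6-methylhepta-1,5-dien-3-yl (2Z)-2-methylbut-2-enoate
Conditions: Ac2O (1.05 equiv), Et3N (1.2 equiv), CH2Cl2, −20 °C
Reagents that add atoms: acetic anhydride, CC(=O)OC(C)=O
Why: Kinetically controlled O-acylation, in which the C5 hydroxyl (neighbours methyl and H) reacts before the C2 hydroxyl (flanked by methoxy and the branched alkenyl group and hydrogen-bonded), while the C3 stereocentre and the Z-angelate are untouched.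

## Compound list

1 | 2-methoxy-3-methylphenol | COc1c(C)cccc1O | starting material
2 | 6-bromo-2-methoxy-3-methylphenol | COc1c(C)ccc(Br)c1O | intermediate
3 | 1-bromo-3-methylbut-2-ene (prenyl bromide) | CC(C)=CCBr | starting material
4 | prop-1-yn-1-ylmagnesium bromide | CC#C[Mg]Br | starting material
5 | 6-methylhept-5-en-2-yne | CC#CCC=C(C)C | intermediate
6 | chlorobis(cyclopentadienyl)[(2E)-6-methylhepta-2,5-dien-2-yl]zirconium | C/C(=C\CC=C(C)C)[Zr](Cl)(C1C=CC=C1)C1C=CC=C1 | intermediate
7 | chloro[(2E)-6-methylhepta-2,5-dien-2-yl]zinc | C/C(=C\CC=C(C)C)[Zn]Cl | intermediate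
8 | 2-methoxy-3-methyl-6-[(2E)-6-methylhepta-2,5-dien-2-yl]phenol | C/C(=C\CC=C(C)C)c1ccc(C)c(OC)c1O | intermediate
9 | 3-methoxy-2-methyl-5-[(2E)-6-methylhepta-2,5-dien-2-yl]cyclohexa-2,5-diene-1,4-dione | C/C(=C\CC=C(C)C)C1=CC(=O)C(C)=C(OC)C1=O | intermediate
10 | angelic acid, (2Z)-2-methylbut-2-enoic acid | C/C=C(/C)C(=O)O | starting material
11 | (3S)-2-(3-hydroxy-5-methoxy-4-methyl-6-oxocyclohexa-2,4-dien-1-ylidene)-6-methylhept-5-en-3-yl (2Z)-2-methylbut-2-enoate (exocyclic alkene geometry not defined) | CC(=C1C=C(O)C(C)=C(OC)C1=O)[C@H](CC=C(C)C)OC(=O)/C(C)=C\C | intermediate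
12 | (3S)-2-(2,5-dihydroxy-3-methoxy-4-methylphenyl)-6-methylhepta-1,5-dien-3-yl (2Z)-2-methylbut-2-enoate | C=C(c1cc(O)c(C)c(OC)c1O)[C@H](CC=C(C)C)OC(=O)/C(C)=C\C | intermediate
13 | (3S)-2-[5-(acetyloxy)-2-hydroxy-3-methoxy-4-methylphenyl]-6-methylhepta-1,5-dien-3-yl (2Z)-2-methylbut-2-enoate | C=C(c1cc(OC(C)=O)c(C)c(OC)c1O)[C@H](CC=C(C)C)OC(=O)/C(C)=C\C | target

## Step count and risks

Total steps: 6. Longest linear sequence: 5 (1 → 2 → 8 → 9 → 12 → 13; the branch 3 + 4 → 5 joins at step 3).

**Step 5 (the proposed new reaction).** Four things can go wrong: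
- the δ-carbon of 9 may be too weakly electrophilic for a carboxylic acid;
- 9 may instead enolise through its doubly allylic CH2 and close to a 2H-chromenol;
- product 12 and unreacted 9 can exchange redox equivalents, which slows conversion;
- the level and sense of induction are unknown.

Fallback (known chemistry, C–O bond still made at the stereocentre), setting out from 2 and coming back at 12. Compound 2 is protected (MOMCl, i-Pr2NEt) as 1-bromo-3-methoxy-2-(methoxymethoxy)-4-methylbenzene F1. Bromine–lithium exchange (n-BuLi, THF, −78 °C) and acylation with N-methoxy-N,5-dimethylhex-4-enamide F2 (made from commercial 5-methylhex-4-enoic acid and MeNHOMe·HCl with a carbodiimide) give 1-[3-methoxy-2-(methoxymethoxy)-4-methylphenyl]-5-methylhex-4-en-1-one F3. Asymmetric enolate hydroxylation (KN(SiMe3)2, −78 °C, then the enantiomer of (camphorsulfonyl)oxaziridine that gives the S alcohol) gives (2S)-2-hydroxy-1-[3-methoxy-2-(methoxymethoxy)-4-methylphenyl]-5-methylhex-4-en-1-one F4. Wittig methylenation (Ph3P=CH2 in excess, THF, 0 °C) gives (3S)-2-[3-methoxy-2-(methoxymethoxy)-4-methylphenyl]-6-methylhepta-1,5-dien-3-ol F5. Yamaguchi esterification with 10 (2,4,6-trichlorobenzoyl chloride, Et3N, toluene; retention) gives (3S)-2-[3-methoxy-2-(methoxymethoxy)-4-methylphenyl]-6-methylhepta-1,5-dien-3-yl (2Z)-2-methylbut-2-enoate F6. Acetal cleavage (ZnBr2, n-PrSH, CH2Cl2, 0 °C) gives (3S)-2-(2-hydroxy-3-methoxy-4-methylphenyl)-6-methylhepta-1,5-dien-3-yl (2Z)-2-methylbut-2-enoate F7. Teuber oxidation (K2[ON(SO3)2]) gives (3S)-2-(5-methoxy-4-methyl-3,6-dioxocyclohexa-1,4-dien-1-yl)-6-methylhepta-1,5-dien-3-yl (2Z)-2-methylbut-2-enoate F8. Reduction with aqueous Na2S2O4 gives 12, and step 6 follows.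

**Step 3 (hydrozirconation and Negishi coupling).** Regiocontrol of the hydrozirconation is only moderate, and the unprotected, electron-rich bromophenol may protonate the zinc reagent or react slowly.

Fallback (carbonyl addition and dehydration in place of cross-coupling), setting out from 2 and coming back at 8. Compound 2 is converted into its O,C-dilithio species (n-BuLi, 2.2 equiv, THF, −78 °C) and added to commercial 6-methylhept-5-en-2-one to give 2-(2-hydroxy-3-methoxy-4-methylphenyl)-6-methylhept-5-en-2-ol F9. Mild dehydration (catalytic pyridinium p-toluenesulfonate, toluene, 80 °C) gives 8 together with its Z and exocyclic isomers; the E isomer is separated on AgNO3-impregnated silica.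

**Step 6 (site-selective acetylation).** Some C2 acetate and diacetate may form if the steric difference between the two phenols is smaller than expected.

Fallback (discrimination by silyl ethers in place of direct acylation), setting out from 12 and coming back at 13. Bis-silylation (t-BuMe2SiOTf, 2,6-lutidine) gives (3S)-2-{2,5-bis[(tert-butyldimethylsilyl)oxy]-3-methoxy-4-methylphenyl}-6-methylhepta-1,5-dien-3-yl (2Z)-2-methylbut-2-enoate F10. Selective cleavage of the unhindered aryl silyl ether (Cs2CO3, DMF/H2O, rt) gives (3S)-2-{2-[(tert-butyldimethylsilyl)oxy]-5-hydroxy-3-methoxy-4-methylphenyl}-6-methylhepta-1,5-dien-3-yl (2Z)-2-methylbut-2-enoate F11. Acetylation (Ac2O, pyridine, 4-dimethylaminopyridine) gives (3S)-2-{5-(acetyloxy)-2-[(tert-butyldimethylsilyl)oxy]-3-methoxy-4-methylphenyl}-6-methylhepta-1,5-dien-3-yl (2Z)-2-methylbut-2-enoate F12. HF·pyridine in THF at 0 °C then gives 13.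

## Further compounds

F1 | step 5 | 1-bromo-3-methoxy-2-(methoxymethoxy)-4-methylbenzene | COCOc1c(Br)ccc(C)c1OC
F2 | step 5 | N-methoxy-N,5-dimethylhex-4-enamide | CON(C)C(=O)CCC=C(C)C
F3 | step 5 | 1-[3-methoxy-2-(methoxymethoxy)-4-methylphenyl]-5-methylhex-4-en-1-one | COCOc1c(C(=O)CCC=C(C)C)ccc(C)c1OC
F4 | step 5 | (2S)-2-hydroxy-1-[3-methoxy-2-(methoxymethoxy)-4-methylphenyl]-5-methylhex-4-en-1-one | COCOc1c(C(=O)[C@@H](O)CC=C(C)C)ccc(C)c1OC
F5 | step 5 | (3S)-2-[3-methoxy-2-(methoxymethoxy)-4-methylphenyl]-6-methylhepta-1,5-dien-3-ol | C=C(c1ccc(C)c(OC)c1OCOC)[C@H](CC=C(C)C)O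
F6 | step 5 | (3S)-2-[3-methoxy-2-(methoxymethoxy)-4-methylphenyl]-6-methylhepta-1,5-dien-3-yl (2Z)-2-methylbut-2-enoate | C=C(c1ccc(C)c(OC)c1OCOC)[C@H](CC=C(C)C)OC(=O)/C(C)=C\C
F7 | step 5 | (3S)-2-(2-hydroxy-3-methoxy-4-methylphenyl)-6-methylhepta-1,5-dien-3-yl (2Z)-2-methylbut-2-enoate | C=C(c1ccc(C)c(OC)c1O)[C@H](CC=C(C)C)OC(=O)/C(C)=C\C
F8 | step 5 | (3S)-2-(5-methoxy-4-methyl-3,6-dioxocyclohexa-1,4-dien-1-yl)-6-methylhepta-1,5-dien-3-yl (2Z)-2-methylbut-2-enoate | C=C(C1=CC(=O)C(C)=C(OC)C1=O)[C@H](CC=C(C)C)OC(=O)/C(C)=C\C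
F9 | step 3 | 2-(2-hydroxy-3-methoxy-4-methylphenyl)-6-methylhept-5-en-2-ol (racemic) | CC(O)(CCC=C(C)C)c1ccc(C)c(OC)c1O
F10 | step 6 | (3S)-2-{2,5-bis[(tert-butyldimethylsilyl)oxy]-3-methoxy-4-methylphenyl}-6-methylhepta-1,5-dien-3-yl (2Z)-2-methylbut-2-enoate | C=C(c1cc(O[Si](C)(C)C(C)(C)C)c(C)c(OC)c1O[Si](C)(C)C(C)(C)C)[C@H](CC=C(C)C)OC(=O)/C(C)=C\C
F11 | step 6 | (3S)-2-{2-[(tert-butyldimethylsilyl)oxy]-5-hydroxy-3-methoxy-4-methylphenyl}-6-methylhepta-1,5-dien-3-yl (2Z)-2-methylbut-2-enoate | C=C(c1cc(O)c(C)c(OC)c1O[Si](C)(C)C(C)(C)C)[C@H](CC=C(C)C)OC(=O)/C(C)=C\C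
F12 | step 6 | (3S)-2-{5-(acetyloxy)-2-[(tert-butyldimethylsilyl)oxy]-3-methoxy-4-methylphenyl}-6-methylhepta-1,5-dien-3-yl (2Z)-2-methylbut-2-enoate | C=C(c1cc(OC(C)=O)c(C)c(OC)c1O[Si](C)(C)C(C)(C)C)[C@H](CC=C(C)C)OC(=O)/C(C)=C\C
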